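**Plan**
Retrosynthesis: remove the C7 silyl ether, cut the C4–O benzoate bond (SN2 with inversion), cut the C1–O benzoate bond back to a C6/C1 oxirane, take that oxygen off the C6=C1 alkene, raise C7 to the ester level, and finally cut C4–O and C5–O to reach methyl benzoate.
Forward: no carbocycle is built. The six-membered ring C1–C6 is the benzene ring of methyl benzoate, dearomatised in the first step; C7 is its ester carbon; the only ring closed later is the transient oxirane at C6/C1.
Stereochemistry: C5 comes from the enzyme; C6 from epoxidation directed by C5–OH; C1 from anti opening of that epoxide; C4 from inversion of the enzyme-set carbinol.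
Enabling feature: ring carbon C6 carries the only carbon branch (C7), and its neighbours C5 and C4 carry contiguous oxygens, with C5 in the configuration that toluene dioxygenase installs next to an arene substituent.

Key step: step 1

Remark: atom labels C1–C7 are those of the target (C1 OBz, C2=C3, C4 OBz, C5 OH, C6 OH and CH2OH, C7 the CH2OH carbon), and the recombinant strain E. coli JM109(pDTG601A) is taken as an available whole-cell catalyst.

**Step 1**
Reactants: 1 methyl benzoate
Product: 2 methyl (5S,6R)-5,6-dihydroxycyclohexa-1,3-diene-1-carboxylate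
Conditions: E. coli JM109(pDTG601A) whole cells expressing toluene dioxygenase, IPTG induction, glucose feed, air, pH 7, 30 °C; EtOAc extraction
Reagents that add atoms: dioxygen, O=O
Why: The non-haem iron oxygenase component of toluene dioxygenase binds methyl benzoate with the ester where the methyl group of toluene would sit, activates O2 at its mononuclear iron centre with two electrons relayed from NADH, and delivers both oxygen atoms suprafacially to the ortho and meta carbons, so the C5–O and C4–O bonds form in one cis event. The closest known reaction type is the whole-cell toluene dioxygenase cis-dihydroxylation of monosubstituted benzenes, which is documented for benzoate esters. No ring is closed: the carbocycle is the arene ring itself, and the C6=C1/C2=C3 diene is what remains of it. Both new stereocentres (C4 and C5) are set by the chiral active site, which exposes one face of the 2,3-bond to the iron-bound oxygen, and their cis relationship follows from transfer of both atoms of one O2 molecule. The step needs ortho,meta site selectivity (not ipso,ortho or meta,para) and no further oxidation to the catechol; the first is secured by the single substituent on C6 that orients the ring in the pocket, the second by a host that carries the dioxygenase genes without the diol dehydrogenase. The electron-poor ring is expected to react more slowly than toluene, which affects titre and not selectivity.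

**Step 2**
Reactants: 2 methyl (5S,6R)-5,6-dihydroxycyclohexa-1,3-diene-1-carboxylate
Product: 3 (1S,2R)-3-(hydroxymethyl)cyclohexa-3,5-diene-1,2-diol
Conditions: iBu2AlH (5 equiv), THF, −78 → −20 °C; Na2SO4·10H2O quench, filtration
Reagents that add atoms: none
Why: Diisobutylaluminium hydride reduces the conjugated ester by 1,2-addition to the primary allylic alcohol (ester-to-alcohol reduction) after the two hydroxyls have become aluminium alkoxides, the non-acidic, non-extractive work-up suits the acid-sensitive and water-soluble diene triol, and no stereocentre is touched.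

**Step 3**
Reactants: 3 (1S,2R)-3-(hydroxymethyl)cyclohexa-3,5-diene-1,2-diol; 4 tert-butyldimethylsilyl chloride
Product: 5 (1S,2R)-3-({[tert-butyl(dimethyl)silyl]oxy}methyl)cyclohexa-3,5-diene-1,2-diol
Conditions: TBSCl (1.05 equiv), imidazole, DMF, −20 → 0 °C
Reagents that add atoms: tert-butyldimethylsilyl chloride (4), CC(C)(C)[Si](C)(C)Cl
Why: Silyl ether formation with a bulky chlorosilane is selective for the unhindered primary C7 hydroxyl over the two secondary ring hydroxyls at low temperature, which masks the hydroxyl that would otherwise react first in the later Mitsunobu step and makes the intermediates lipophilic.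

**Step 4**
Reactants: 5 (1S,2R)-3-({[tert-butyl(dimethyl)silyl]oxy}methyl)cyclohexa-3,5-diene-1,2-diol
Product: 6 (1S,2S,3S,6R)-1-({[tert-butyl(dimethyl)silyl]oxy}methyl)-7-oxabicyclo[4.1.0]hept-4-ene-2,3-diol (C6/C1 epoxide on the face of the C5 and C4 hydroxyls)
Conditions: VO(acac)2 (5 mol %), tBuOOH (1.1 equiv, decane solution), CH2Cl2, 0 °C
Reagents that add atoms: tert-butyl hydroperoxide, CC(C)(C)OO
Why: In this vanadium-catalysed hydroxyl-directed epoxidation of an allylic alcohol, the C5 hydroxyl (held pseudoaxial by allylic strain with the C6 substituent) binds the vanadium alkylperoxide and delivers oxygen to its own face of the adjacent, more nucleophilic trisubstituted C6=C1 bond, which sets C6 cis to C5–OH, whereas the pseudoequatorial C4 hydroxyl is poorly placed to direct attack on the disubstituted C2=C3 bond.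

**Step 5**
Reactants: 6 the cis epoxy diol; 7 benzoic acid
Product: 8 (1S,4S,5S,6S)-6-({[tert-butyl(dimethyl)silyl]oxy}methyl)-4,5,6-trihydroxycyclohex-2-en-1-yl benzoate
Conditions: PhCO2H (2 equiv), Ti(OiPr)4 (1.5 equiv), CH2Cl2, rt; aqueous tartaric acid work-up
Reagents that add atoms: benzoic acid (7), O=C(O)c1ccccc1
Why: In this Ti(OiPr)4-mediated C3-selective opening of a 2,3-epoxy alcohol by a carboxylic acid, titanium chelated by C5–O and the oxirane oxygen activates the epoxide and benzoate attacks the secondary, allylic C1 from the face opposite the oxirane (SN2, inversion) and not the tertiary C6, giving the C1 benzoate trans to the retained C6 hydroxyl.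

**Step 6**
Reactants: 8 the C1 monobenzoate triol; 7 benzoic acid
Product: 9 (1S,4R,5S,6S)-6-({[tert-butyl(dimethyl)silyl]oxy}methyl)-5,6-dihydroxycyclohex-2-ene-1,4-diyl dibenzoate
Conditions: PPh3 (1.3 equiv), diisopropyl azodicarboxylate (1.3 equiv), PhCO2H (1.3 equiv), THF, 0 °C → rt
Reagents that add atoms: benzoic acid (7), O=C(O)c1ccccc1
Why: In this Mitsunobu esterification only the allylic secondary C4 hydroxyl is readily activated as its oxyphosphonium ion (C5–OH is flanked by the fully substituted C6, C6–OH is tertiary, and the cis-vicinal C5 hydroxyl cannot close an epoxide), and benzoate displaces it by SN2 with inversion to set C4 trans to C5–OH, a site selectivity known for the allylic hydroxyl of the cis-diol in shikimate esters.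

**Step 7**
Reactants: 9 the silyl-protected dibenzoate
Product: 10 (1S,4R,5S,6S)-5,6-dihydroxy-6-(hydroxymethyl)cyclohex-2-ene-1,4-diyl dibenzoate (CNP0212417.1)
Conditions: HF·pyridine, pyridine, THF, 0 °C → rt
Reagents that add atoms: none
Why: Fluoride-mediated silyl ether cleavage under buffered, weakly acidic conditions removes only the primary TBS group, and avoiding basic fluoride prevents migration of the C1 or C4 benzoate onto the neighbouring free hydroxyls, so no stereocentre is affected.

**Compound list**
1 | methyl benzoate | COC(=O)c1ccccc1 | starting material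
2 | methyl (5S,6R)-5,6-dihydroxycyclohexa-1,3-diene-1-carboxylate | COC(=O)C1=CC=C[C@H](O)[C@@H]1O | intermediate
3 | (1S,2R)-3-(hydroxymethyl)cyclohexa-3,5-diene-1,2-diol | OCC1=CC=C[C@H](O)[C@@H]1O | intermediate
4 | tert-butyldimethylsilyl chloride | CC(C)(C)[Si](C)(C)Cl | starting material
5 | (1S,2R)-3-({[tert-butyl(dimethyl)silyl]oxy}methyl)cyclohexa-3,5-diene-1,2-diol | CC(C)(C)[Si](C)(C)OCC1=CC=C[C@H](O)[C@@H]1O | intermediate
6 | (1S,2S,3S,6R)-1-({[tert-butyl(dimethyl)silyl]oxy}methyl)-7-oxabicyclo[4.1.0]hept-4-ene-2,3-diol | CC(C)(C)[Si](C)(C)OC[C@@]12O[C@@H]1C=C[C@H](O)[C@@H]2O | intermediate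
7 | benzoic acid | O=C(O)c1ccccc1 | starting material
8 | (1S,4S,5S,6S)-6-({[tert-butyl(dimethyl)silyl]oxy}methyl)-4,5,6-trihydroxycyclohex-2-en-1-yl benzoate | O=C(O[C@H]1C=C[C@H](O)[C@H](O)[C@@]1(O)CO[Si](C)(C)C(C)(C)C)c1ccccc1 | intermediate
9 | (1S,4R,5S,6S)-6-({[tert-butyl(dimethyl)silyl]oxy}methyl)-5,6-dihydroxycyclohex-2-ene-1,4-diyl dibenzoate | O=C(O[C@H]1C=C[C@@H](OC(=O)c2ccccc2)[C@H](O)[C@@]1(O)CO[Si](C)(C)C(C)(C)C)c1ccccc1 | intermediate
10 | (1S,4R,5S,6S)-5,6-dihydroxy-6-(hydroxymethyl)cyclohex-2-ene-1,4-diyl dibenzoate | O=C(O[C@H]1C=C[C@@H](OC(=O)c2ccccc2)[C@H](O)[C@@]1(O)CO)c1ccccc1 | target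

**Count**
Total steps: 7. Longest linear sequence: 7 steps, from methyl benzoate 1 to 10.

**Steps most likely to fail**

Step 4. Site selectivity between the two alkenes may be poor, because the C4 hydroxyl is itself allylic to C2=C3 and can direct the oxidant there. The vanadium catalyst may also oxidise the C4 carbinol, after which the ring aromatises. Fallback, setting out from 5: remove the competing directing group before oxidation. TESCl and imidazole at −40 °C should silylate the less hindered C4 hydroxyl to give the C4 triethylsilyl ether of 5 F1, in which only C5–OH is free. VO(acac)2/tBuOOH then has a single hydroxyl to bind and should give the C6/C1 cis epoxide F2. Ti(OiPr)4/PhCO2H opening at C1 gives the C1 benzoate still carrying the C4 triethylsilyl ether F3. Pyridinium p-toluenesulfonate in MeOH at 0 °C removes the secondary triethylsilyl group in the presence of the primary TBS ether, and the sequence rejoins the route at 8.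

Step 6. Activation may not stay at C4, benzoate may enter with allylic transposition at C2, or the oxyphosphonium ion may eliminate to a diene. Fallback, setting out from 8: invert C4 by oxidation and directed reduction instead of displacement. MnO2 in CH2Cl2 oxidises only the allylic C4 carbinol to the C4 enone F4. Me4NBH(OAc)3 in MeCN/AcOH at −20 °C, bound to the C5 and C6 hydroxyls, delivers hydride to their face of the ketone and gives the C4-epimeric triol F5, with C4–OH trans to C5–OH. Benzoyl chloride (1.05 equiv) and pyridine at −40 °C acylate the accessible allylic C4 hydroxyl in preference to the hindered C5 and tertiary C6 hydroxyls, and the sequence rejoins the route at 9.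

Step 2. The diene triol may dehydrate and aromatise on work-up, or be lost with the aluminium salts because of its water solubility. Fallback, setting out from 2: carry the diol through the reduction as base-labile silyl ethers. Me3SiCl/Et3N gives the bis(trimethylsilyl) ether of 2 F6. iBu2AlH (2.2 equiv) at −78 °C reduces it to the lipophilic bis(trimethylsilyl) ether of 3 F7, with C7–OH free. TBSCl/imidazole gives the fully silylated triol F8. K2CO3 in MeOH at 0 °C cleaves the two trimethylsilyl ethers under basic conditions that the diene tolerates and leaves the TBS ether, and the sequence rejoins the route at 5.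

**Further compounds**
F1 | step 4 | C4 triethylsilyl ether of 5, (1R,6S)-2-({[tert-butyl(dimethyl)silyl]oxy}methyl)-6-[(triethylsilyl)oxy]cyclohexa-2,4-dien-1-ol | CC(C)(C)[Si](C)(C)OCC1=CC=C[C@H](O[Si](CC)(CC)CC)[C@@H]1O
F2 | step 4 | C6/C1 cis epoxide of F1 (oxirane on the face of C5–OH) | CC(C)(C)[Si](C)(C)OC[C@@]12O[C@@H]1C=C[C@H](O[Si](CC)(CC)CC)[C@@H]2O
F3 | step 4 | C4 triethylsilyl ether of 8 | O=C(O[C@H]1C=C[C@H](O[Si](CC)(CC)CC)[C@H](O)[C@@]1(O)CO[Si](C)(C)C(C)(C)C)c1ccccc1
F4 | step 6 | C4 ketone (enone) derived from 8 | O=C(O[C@H]1C=CC(=O)[C@H](O)[C@@]1(O)CO[Si](C)(C)C(C)(C)C)c1ccccc1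
F5 | step 6 | C4 epimer of 8 (C4–OH trans to C5–OH) | O=C(O[C@H]1C=C[C@@H](O)[C@H](O)[C@@]1(O)CO[Si](C)(C)C(C)(C)C)c1ccccc1
F6 | step 2 | bis(trimethylsilyl) ether of 2 | COC(=O)C1=CC=C[C@H](O[Si](C)(C)C)[C@@H]1O[Si](C)(C)C
F7 | step 2 | C4,C5-bis(trimethylsilyl) ether of 3 (C7–OH free) | OCC1=CC=C[C@H](O[Si](C)(C)C)[C@@H]1O[Si](C)(C)C
F8 | step 2 | C4,C5-bis(trimethylsilyl) ether of 5 | CC(C)(C)[Si](C)(C)OCC1=CC=C[C@H](O[Si](C)(C)C)[C@@H]1O[Si](C)(C)C
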